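Remark on the chemistry: the target is read as the trans-(3R,4R) lactone. The formyl-bearing carbon of 9 and C4 of 12 share the same CIP order (C5 > C3 > C7), so (3R) in 9 is the arrangement needed for (4R) in 12. No structural correction was found necessary.

## Structural features

The target is a 3,4-dibenzyl-γ-butyrolactone (O1, carbonyl C2, C3, C4, C5). A 3,4,5-trimethoxybenzyl group (ring A, benzylic carbon C7') sits on C3 and a 4-hydroxy-3,5-dimethoxybenzyl group (ring B, benzylic carbon C7) on C4. C3 and C4 are adjacent stereocentres, both R, with the benzyl groups trans. C3 is α to the carbonyl and can be epimerised to the more stable trans arrangement, whereas C4 has no acidifying neighbour and must be set absolutely. The two aryl groups differ by a single O-methyl group, so each must be delivered to its own carbon without relying on a reactivity difference between two nearly identical benzyl electrophiles. The fragile elements are the free, electron-rich phenol (oxidation, O-alkylation), the lactone (opening by alkoxide or hydroxide) and both arenes, whose positions ortho to the benzylic carbons are activated enough to close onto a carbonyl electrophile at C5 under acid. The real difficulty is therefore the single non-correctable centre C4, together with the wish to carry the phenol unprotected. The key step uses the phenol as the activating group: only ring B has OH para to its benzylic carbon, so C7 can become the exocyclic CH2 of a para-quinone methide, and C4, as the α-carbon of an aldehyde whose formyl carbon is C5, attacks it as a chiral enamine.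

## Logic of the disconnections

12 to 11. No skeletal bond is cut; only the C3–H bond is treated as adjustable. C3 is the sole enolisable stereocentre and trans is the thermodynamic arrangement, so its configuration need not be controlled earlier. The gain is that asymmetric synthesis has to deliver C4 only. The forward step must reach the lactone enolate without touching C4, and the equilibrium must lie well on the trans side.

11 to 9 (through 10). The acyl bond C2–O1 is cut and C5 is raised to the aldehyde level. This exposes C4 as the α-carbon of an aldehyde, the position an amine catalyst can functionalise. The forward step must reduce 9 before C4 can epimerise, and acid may be admitted only after the formyl group is gone, because ring A can close onto C5.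

9 to 4 and 8, and 8 to 7. The C4–C7 bond is cut. C7 is para to the only free phenol, so it is the natural electrophilic carbon of 8, and C4 is the natural enamine carbon of 4. The cut gives two halves of similar size, needs no protecting group and creates one stereocentre under catalyst control. Because 8 cannot be stored, it is released from 7 in the flask. The precursor pair is designed as follows:
- 4 is racemic at C3 on purpose, since that centre is equilibrated at the end.
- 4 is made and handled without acid.
- 4 is the limiting component, and the one-step compound 7 is used in excess and added in portions.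

The forward step demands facial selectivity that is set by the catalyst and not by C3, and a concentration of 8 low enough that C-alkylation outruns its self-destruction.

7 to 5 and 6. The C7–S bond is cut. The para-hydroxybenzylic alcohol ionises readily and the sulfinate is a good sulfur nucleophile, so one step suffices. The step must favour capture by sulfinate over alkylation of a second arene.

4 to 3. The formyl group is traced to a terminal alkene, so the C5=CH2 bond is cut in the forward sense. An alkene is inert to the enolate chemistry before it and can be cleaved under buffered, non-acidic conditions. The oxidant must leave the electron-rich ring A alone.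

3 to 1 and 2. The C3–C7' bond is cut. This is an ester enolate alkylation with a benzylic bromide, which places ring A on C3 unambiguously. The only demands are monoalkylation and kinetic enolate formation at low temperature.

## Other disconnections considered

Alternative 1: The cut is O1–C5. Lactone A2, (R)-4-(4-benzyloxy-3,5-dimethoxybenzyl)dihydrofuran-2(3H)-one, is traced to the prochiral cyclobutanone A1, 3-(4-benzyloxy-3,5-dimethoxybenzyl)cyclobutan-1-one.
- Forward: a chiral Brønsted acid or a chiral Sc(OTf)3 complex with aqueous H2O2 (or a Baeyer–Villiger monooxygenase) forms the Criegee adduct and lets one of the two enantiotopic ring CH2 groups migrate to oxygen. The enolate of A2 is then alkylated with 2 anti to the C4 substituent to give A3, the O-benzyl ether of 12, and hydrogenolysis would give 12.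
- In its favour: C3 is set kinetically and trans by the existing centre. On this point it is better than the chosen plan, which needs a separate equilibration and has to remove an equilibrium remnant of the cis isomer. It is equal on placing the two aryl groups (ring B is built into A1, ring A arrives with 2).
- Against it: the differentiating group of A1 is a benzyl, one CH2 away from the four-membered ring, so the two migrating CH2 groups differ little and selectivity is expected to depend heavily on the catalyst. A peroxide is used next to an electron-rich arene. The phenol must be masked through the ketene cycloaddition and the enolate alkylation. A1 itself needs about three steps (O-benzylation of an allylarene, ketene [2+2] cycloaddition, reductive dechlorination).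
- Comparison: both plans rest on one catalytic enantioselective event. The chosen one discriminates the two faces of an enamine directly beside the shielding group, while the alternative has the more dependable second stereocentre. The count is about six linear steps with two protecting-group operations against five with none.

Alternative 2: The cut is C7–ring B. Keto lactone A6, (3S,4R)-4-(4-benzyloxy-3,5-dimethoxybenzyl)-3-(3,4,5-trimethoxybenzoyl)dihydrofuran-2(3H)-one, is traced to the cyclopropane-fused lactone A4, (1S,5R)-1-(3,4,5-trimethoxybenzoyl)-3-oxabicyclo[3.1.0]hexan-2-one, and the aryl Grignard reagent A5, (4-benzyloxy-3,5-dimethoxyphenyl)magnesium bromide.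
- Forward: A5 and CuBr·SMe2 give an aryl cuprate (monovalent copper) that opens the doubly activated cyclopropane at its CH2 in a homoconjugate, SN2-like addition. The C7–C3 bond breaks and the β-keto lactone enolate is protonated to trans A6. Hydrogenolysis over Pd/C in acid would then remove both the C7' ketone oxygen and the O-benzyl group to reach 12.
- In its favour: C4 is a spectator whose configuration is already fixed in A4 (from a chiral-pool three-carbon unit or an asymmetric cyclopropanation) and cannot erode in the key step. On certainty of absolute configuration at the moment of bond formation it is the better plan. C3 of A6 is doubly activated, so trans is reached without a separate operation. A single operation after the key step finishes the synthesis, which is equal to or better than two.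
- Against it: aryl cuprates are reluctant partners in cyclopropane opening, and the aryl ketone of A4 invites 1,2-addition. Only one aryl ligand on copper is transferred. Making enantiopure A4 with an aroyl group at the bridgehead takes several steps. Ring B must be carried as a benzyl ether and an aryl halide. C7' is introduced at the wrong oxidation level.
- Comparison: the alternative is mechanistically more secure on stereochemistry but less secure on reactivity and chemoselectivity. It is clearly longer, at about nine steps in all against six.

Alternative 3: The cut is the central C3–C4 bond. Coupling product A9, tert-butyl (2R,3R)-3-[(S)-4-benzyl-2-oxooxazolidine-3-carbonyl]-4-(4-benzyloxy-3,5-dimethoxyphenyl)-2-(3,4,5-trimethoxybenzyl)butanoate, is traced to imide A7, (S)-4-benzyl-3-[3-(4-benzyloxy-3,5-dimethoxyphenyl)propanoyl]oxazolidin-2-one, and ester A8, tert-butyl 3-(3,4,5-trimethoxyphenyl)propanoate.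
- Forward: the two lithium enolates are mixed and oxidised with Fe(acac)3 (trivalent iron, two equivalents). One enolate becomes an α-carbonyl radical that is captured by the other, with the oxazolidinone auxiliary shielding one face at C4. LiBH4 would then reduce the imide to the C5 carbinol and release the auxiliary. Acid closes the lactone with loss of the tert-butyl group, base equilibrates C3, and hydrogenolysis frees the phenol.
- In its favour: it is the most convergent cut. The molecule is halved at its centre into two hydrocinnamic acid derivatives of equal size, each one or two steps from commercial acids, and both stereocentres are addressed in one bond formation. On convergence it is the better plan. It is equal on placing the aryl groups.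
- Against it: homocoupling is the statistical competitor and is held back only by an excess of one partner. The auxiliary is stoichiometric and the oxidant is used in two-fold amount, against a catalytic amine in the chosen plan. The phenol cannot be free, because the oxidant would convert a syringyl phenoxide into a phenoxyl radical. Control at C3 by an achiral ester enolate is expected to be weak, so the same final equilibration is needed (equal). Four operations follow the key step against two.
- Comparison: about eight steps in all against six.

Key step: step 4

## Route

Step 1
Reactants: 1 methyl pent-4-enoate; 2 3,4,5-trimethoxybenzyl bromide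
Product: 3 methyl 2-(3,4,5-trimethoxybenzyl)pent-4-enoate (racemic)
Conditions: LiN(iPr)2 (1.05 equiv), THF, −78 °C, 45 min; then 2 (0.95 equiv), −78 → 0 °C
Reagents that add atoms: none
Why: Kinetic lithium enolate formation from the ester and SN2 alkylation with a reactive benzylic bromide (ester enolate alkylation) should give the monoalkylated ester; the new centre (C3) is formed racemic on purpose because it is equilibrated in step 6.

Step 2
Reactants: 3 methyl 2-(3,4,5-trimethoxybenzyl)pent-4-enoate
Product: 4 methyl 4-oxo-2-(3,4,5-trimethoxybenzyl)butanoate (racemic)
Conditions: K2OsO4·2H2O (2 mol %), NaIO4 (4 equiv), 2,6-lutidine (2 equiv), 1,4-dioxane/H2O (3:1), rt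
Reagents that add atoms: sodium periodate, [Na+].[O-][I](=O)(=O)=O (terminal source of the formyl oxygen, relayed through the osmium catalyst)
Why: Lemieux–Johnson oxidation (catalytic dihydroxylation with periodate glycol cleavage in the same flask, lutidine-buffered) should convert the terminal alkene into the aldehyde with loss of one carbon; the near-neutral medium is chosen because ring A is electron-rich and a γ-aryl aldehyde of this kind can undergo acid-promoted Friedel–Crafts closure.

Step 3
Reactants: 5 4-(hydroxymethyl)-2,6-dimethoxyphenol; 6 sodium 4-methylbenzenesulfinate
Product: 7 2,6-dimethoxy-4-[(4-methylphenyl)sulfonylmethyl]phenol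
Conditions: 6 (1.5 equiv), HCO2H/H2O (1:1), rt, 16 h
Reagents that add atoms: none
Why: Acid-promoted ionisation of the para-hydroxybenzylic alcohol gives a stabilised benzylic cation (protonated quinone methide) that the sulfinate captures at sulfur (SN1-type sulfone formation); any O-bound sulfinate ester re-ionises under the conditions, and excess sulfinate should outrun ring alkylation of a second molecule.

Step 4
Reactants: 4 methyl 4-oxo-2-(3,4,5-trimethoxybenzyl)butanoate; 7 2,6-dimethoxy-4-[(4-methylphenyl)sulfonylmethyl]phenol
Product: 9 methyl (3R)-3-formyl-4-(4-hydroxy-3,5-dimethoxyphenyl)-2-(3,4,5-trimethoxybenzyl)butanoate (both C2 epimers), via quinone methide 8 (not isolated)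
Conditions: (R)-α,α-diphenylprolinol trimethylsilyl ether (20 mol %), NaHCO3 (sat. aq., 3 equiv), CH2Cl2, 0 °C → rt; 7 (1.5 equiv) added in three portions; crude 9 taken on at once
Reagents that add atoms: none
Why: NaHCO3 deprotonates the phenol of 7 and 1,6-elimination of sulfinate releases 8 at a low, steady concentration, while the amine condenses with 4 to the E-configured, s-trans enamine. The enamine β-carbon (C4) adds to the exocyclic CH2 of 8 in a 1,6-conjugate (vinylogous Michael) addition driven by rearomatisation of ring B, and hydrolysis of the iminium ion frees 9 and the catalyst; the closest known reaction type is the enamine-catalysed α-alkylation of aldehydes with para-quinone methides, including those released in the flask from sulfones. No ring closes and one C–C bond (C4–C7) is formed. The new stereocentre C4 is set by the catalyst: the CPh2(OSiMe3) group of the (R)-amine blocks the Si face of the enamine, attack on the Re face should give (R) at C4, and because the electrophilic carbon is an unsubstituted CH2 no second centre and no syn/anti question arises. The racemic centre C3 lies one atom further from nitrogen than the reacting carbon and outside the shielded region, so catalyst control is expected to dominate for both enantiomers of 4, and both C3 epimers of 9 are usable. No control is needed between the two aryl groups, since ring A has no free para-hydroxyl and cannot form a quinone methide. Chemoselectivity rests on keeping 8 scarce, so that C-alkylation of the enamine outruns hydration, phenoxide O-alkylation and oligomerisation; the α-branched product no longer forms an enamine with the bulky amine, which prevents dialkylation and protects C4 from racemisation.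

Step 5
Reactants: 9 methyl (3R)-3-formyl-4-(4-hydroxy-3,5-dimethoxyphenyl)-2-(3,4,5-trimethoxybenzyl)butanoate (both C2 epimers)
Product: 11 (4R)-4-(4-hydroxy-3,5-dimethoxybenzyl)-3-(3,4,5-trimethoxybenzyl)dihydrofuran-2(3H)-one (both C3 epimers), via hydroxy ester 10 (not isolated)
Conditions: NaBH4 (1.5 equiv), MeOH/CH2Cl2 (1:1), 0 °C, 20 min; then 1 M HCl to pH 2, extraction; p-TsOH·H2O (5 mol %), CH2Cl2, rt
Reagents that add atoms: none
Why: Chemoselective borohydride reduction of the aldehyde (the ester is untouched at 0 °C) removes the enolisable formyl group before C4 can epimerise, and the γ-hydroxy ester then closes by acid-catalysed lactonisation (5-exo-trig transesterification) with loss of methanol. Acid is admitted only after the aldehyde is consumed, so no carbonyl electrophile is left for ring A to attack.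

Step 6
Reactants: 11 (4R)-4-(4-hydroxy-3,5-dimethoxybenzyl)-3-(3,4,5-trimethoxybenzyl)dihydrofuran-2(3H)-one (both C3 epimers)
Product: 12 (3R,4R)-4-(4-hydroxy-3,5-dimethoxybenzyl)-3-(3,4,5-trimethoxybenzyl)dihydrofuran-2(3H)-one
Conditions: DBU (3 equiv), toluene, 100 °C, argon; then 1 M HCl work-up
Reagents that add atoms: none
Why: Base-mediated epimerisation through the lactone enolate (thermodynamic control) should converge both C3 epimers on the trans lactone, in which the two benzyl groups avoid each other; C4 carries no acidic hydrogen and keeps its configuration. Excess base is used because the phenol consumes one equivalent, and air is excluded to protect the phenoxide.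

## Compound list

1 | methyl pent-4-enoate | C=CCCC(=O)OC | starting material
2 | 3,4,5-trimethoxybenzyl bromide | COc1cc(CBr)cc(OC)c1OC | starting material
3 | methyl 2-(3,4,5-trimethoxybenzyl)pent-4-enoate (racemic) | C=CCC(Cc1cc(OC)c(OC)c(OC)c1)C(=O)OC | intermediate
4 | methyl 4-oxo-2-(3,4,5-trimethoxybenzyl)butanoate (racemic) | COC(=O)C(CC=O)Cc1cc(OC)c(OC)c(OC)c1 | intermediate
5 | 4-(hydroxymethyl)-2,6-dimethoxyphenol | COc1cc(CO)cc(OC)c1O | starting material
6 | sodium 4-methylbenzenesulfinate | Cc1ccc(S(=O)[O-])cc1.[Na+] | starting material
7 | 2,6-dimethoxy-4-[(4-methylphenyl)sulfonylmethyl]phenol | COc1cc(CS(=O)(=O)c2ccc(C)cc2)cc(OC)c1O | intermediate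
8 | 2,6-dimethoxy-4-methylidenecyclohexa-2,5-dien-1-one (quinone methide, not isolated) | C=C1C=C(OC)C(=O)C(OC)=C1 | intermediate
9 | methyl (3R)-3-formyl-4-(4-hydroxy-3,5-dimethoxyphenyl)-2-(3,4,5-trimethoxybenzyl)butanoate (both C2 epimers) | COC(=O)C(Cc1cc(OC)c(OC)c(OC)c1)[C@H](C=O)Cc1cc(OC)c(O)c(OC)c1 | intermediate
10 | methyl (3R)-4-(4-hydroxy-3,5-dimethoxyphenyl)-3-(hydroxymethyl)-2-(3,4,5-trimethoxybenzyl)butanoate (both C2 epimers, not isolated) | COC(=O)C(Cc1cc(OC)c(OC)c(OC)c1)[C@H](CO)Cc1cc(OC)c(O)c(OC)c1 | intermediate
11 | (4R)-4-(4-hydroxy-3,5-dimethoxybenzyl)-3-(3,4,5-trimethoxybenzyl)dihydrofuran-2(3H)-one (both C3 epimers) | COc1cc(C[C@H]2COC(=O)C2Cc2cc(OC)c(OC)c(OC)c2)cc(OC)c1O | intermediate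
12 | (3R,4R)-4-(4-hydroxy-3,5-dimethoxybenzyl)-3-(3,4,5-trimethoxybenzyl)dihydrofuran-2(3H)-one | COc1cc(C[C@H]2COC(=O)[C@@H]2Cc2cc(OC)c(OC)c(OC)c2)cc(OC)c1O | target

## Step count and least certain steps

Total step count: 6. Longest linear sequence: 5 steps (steps 1, 2, 4, 5, 6); step 3 is a one-step branch.

**Step 4 (key step).** The β-branched aldehyde may form its enamine slowly, so the quinone methide could be consumed by hydration, O-alkylation of phenoxides and oligomerisation before it is trapped. The catalyst nitrogen may also be benzylated and taken out of the cycle. Facial selectivity may be eroded for the enantiomer of 4 whose C3 centre is mismatched with the catalyst.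

The fallback sets out from 7 and comes back at 12. The same amine-catalysed 1,6-addition is run with commercial, unbranched methyl 4-oxobutanoate, which has no neighbouring stereocentre and can be used in large excess. It would give methyl (3R)-3-formyl-4-(4-hydroxy-3,5-dimethoxyphenyl)butanoate F1. NaBH4 reduction gives methyl (3R)-4-(4-hydroxy-3,5-dimethoxyphenyl)-3-(hydroxymethyl)butanoate F2, which closes under catalytic acid to (4R)-4-(4-hydroxy-3,5-dimethoxybenzyl)dihydrofuran-2(3H)-one F3. F3 is converted with LiN(SiMe3)2 (2.2 equiv, THF, −78 °C) into its phenoxide–enolate dianion and alkylated at the enolate carbon with 2, anti to the C4 substituent, to give 12 directly. This detour introduces ring A after the stereocentre and sets C3 kinetically, so step 6 is not needed.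

**Step 3.** The benzylic cation may alkylate the activated ring of a second molecule (self-condensation) faster than it is captured by sulfinate, because the ring positions ortho to the methoxy groups are strongly activated under acid.

The fallback sets out from 6 and comes back at 7. Commercial 2,6-dimethoxyphenol is aminomethylated at its para position with aqueous formaldehyde and dimethylamine (Mannich reaction) to 4-[(dimethylamino)methyl]-2,6-dimethoxyphenol F4. F4 is heated with 6 in aqueous DMF. Thermal loss of dimethylamine releases 8 without acid, and 6 captures it at sulfur to give 7.

**Step 2.** Over-oxidation of the aldehyde or incomplete glycol cleavage may lower the return, and the aldehyde may be lost on purification through hydrate formation or air oxidation.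

The fallback sets out from 2 and comes back at 4. The lithium enolate of commercial methyl 4,4-dimethoxybutanoate (LiN(iPr)2, THF, −78 °C) is alkylated with 2 to methyl 4,4-dimethoxy-2-(3,4,5-trimethoxybenzyl)butanoate F5. The acetal is then hydrolysed under the mildest conditions available (Amberlyst-15 in wet acetone at rt) to give 4. Strong acid is excluded there because of the ring A closure noted above.

**Step 6.** The phenoxide formed first may tie up the base, separate from toluene or be oxidised by adventitious air, so equilibration could stall before the trans/cis equilibrium is reached. A residual cis fraction at equilibrium would have to be removed by chromatography or crystallisation.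

The fallback sets out from 11 and comes back at 12. The phenol is silylated (tBuMe2SiCl, imidazole, DMF) to (4R)-4-[4-(tert-butyldimethylsilyloxy)-3,5-dimethoxybenzyl]-3-(3,4,5-trimethoxybenzyl)dihydrofuran-2(3H)-one F6 (both C3 epimers). F6 is equilibrated with DBU in toluene at 100 °C to (3R,4R)-4-[4-(tert-butyldimethylsilyloxy)-3,5-dimethoxybenzyl]-3-(3,4,5-trimethoxybenzyl)dihydrofuran-2(3H)-one F7. Desilylation with Bu4NF buffered with AcOH (THF, 0 °C) gives 12. If the shortfall is thermodynamic and not kinetic, the detour described under step 4 sets C3 by alkylation instead.

## Further compounds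

F1 | step 4 | methyl (3R)-3-formyl-4-(4-hydroxy-3,5-dimethoxyphenyl)butanoate | COC(=O)C[C@H](C=O)Cc1cc(OC)c(O)c(OC)c1
F2 | step 4 | methyl (3R)-4-(4-hydroxy-3,5-dimethoxyphenyl)-3-(hydroxymethyl)butanoate | COC(=O)C[C@H](CO)Cc1cc(OC)c(O)c(OC)c1
F3 | step 4 | (4R)-4-(4-hydroxy-3,5-dimethoxybenzyl)dihydrofuran-2(3H)-one | O=C1C[C@@H](Cc2cc(OC)c(O)c(OC)c2)CO1
F4 | step 3 | 4-[(dimethylamino)methyl]-2,6-dimethoxyphenol | CN(C)Cc1cc(OC)c(O)c(OC)c1
F5 | step 2 | methyl 4,4-dimethoxy-2-(3,4,5-trimethoxybenzyl)butanoate (racemic) | COC(=O)C(CC(OC)OC)Cc1cc(OC)c(OC)c(OC)c1
F6 | step 6 | (4R)-4-[4-(tert-butyldimethylsilyloxy)-3,5-dimethoxybenzyl]-3-(3,4,5-trimethoxybenzyl)dihydrofuran-2(3H)-one (both C3 epimers) | COc1cc(C[C@H]2COC(=O)C2Cc2cc(OC)c(OC)c(OC)c2)cc(OC)c1O[Si](C)(C)C(C)(C)C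
F7 | step 6 | (3R,4R)-4-[4-(tert-butyldimethylsilyloxy)-3,5-dimethoxybenzyl]-3-(3,4,5-trimethoxybenzyl)dihydrofuran-2(3H)-one | COc1cc(C[C@H]2COC(=O)[C@@H]2Cc2cc(OC)c(OC)c(OC)c2)cc(OC)c1O[Si](C)(C)C(C)(C)C
A1 | alternative 1 | 3-(4-benzyloxy-3,5-dimethoxybenzyl)cyclobutan-1-one | O=C1CC(Cc2cc(OC)c(OCc3ccccc3)c(OC)c2)C1
A2 | alternative 1 | (R)-4-(4-benzyloxy-3,5-dimethoxybenzyl)dihydrofuran-2(3H)-one | O=C1C[C@@H](Cc2cc(OC)c(OCc3ccccc3)c(OC)c2)CO1
A3 | alternative 1 | (3R,4R)-4-(4-benzyloxy-3,5-dimethoxybenzyl)-3-(3,4,5-trimethoxybenzyl)dihydrofuran-2(3H)-one | COc1cc(C[C@H]2COC(=O)[C@@H]2Cc2cc(OC)c(OC)c(OC)c2)cc(OC)c1OCc1ccccc1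
A4 | alternative 2 | (1S,5R)-1-(3,4,5-trimethoxybenzoyl)-3-oxabicyclo[3.1.0]hexan-2-one | O=C(c1cc(OC)c(OC)c(OC)c1)[C@]12C[C@H]1COC2=O
A5 | alternative 2 | (4-benzyloxy-3,5-dimethoxyphenyl)magnesium bromide | COc1cc([Mg]Br)cc(OC)c1OCc1ccccc1
A6 | alternative 2 | (3S,4R)-4-(4-benzyloxy-3,5-dimethoxybenzyl)-3-(3,4,5-trimethoxybenzoyl)dihydrofuran-2(3H)-one | O=C(c1cc(OC)c(OC)c(OC)c1)[C@H]1C(=O)OC[C@@H]1Cc1cc(OC)c(OCc2ccccc2)c(OC)c1
A7 | alternative 3 | (S)-4-benzyl-3-[3-(4-benzyloxy-3,5-dimethoxyphenyl)propanoyl]oxazolidin-2-one | COc1cc(CCC(=O)N2[C@@H](Cc3ccccc3)COC2=O)cc(OC)c1OCc1ccccc1
A8 | alternative 3 | tert-butyl 3-(3,4,5-trimethoxyphenyl)propanoate | COc1cc(CCC(=O)OC(C)(C)C)cc(OC)c1OC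
A9 | alternative 3 | tert-butyl (2R,3R)-3-[(S)-4-benzyl-2-oxooxazolidine-3-carbonyl]-4-(4-benzyloxy-3,5-dimethoxyphenyl)-2-(3,4,5-trimethoxybenzyl)butanoate | COc1cc(C[C@@H](C(=O)N2[C@@H](Cc3ccccc3)COC2=O)[C@H](C(=O)OC(C)(C)C)Cc2cc(OC)c(OC)c(OC)c2)cc(OC)c1OCc1ccccc1
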